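**Retrosynthetic overview**
1. Target 16 ⇐ amide-ester 15 by one hydride reduction (C3 amide → CH2OH, side-chain ester → CH2OH).
2. 15 ⇐ benzofuran amide 7 + ketone 13: the C2–C1′ bond is made by adding the ketyl (carbonyl carbon of 13 as nucleophile) to C2 of the benzofuran; this sets C1′ and C2, and base equilibration then sets C3 trans.
3. 7 ⇐ 5-bromo-o-vanillin + ethyl diazoacetate (benzofuran annulation), amidation, Negishi coupling with a zinc homoenolate.
4. 13 ⇐ 1,4-dimethoxybenzene: Birch reduction, mono-hydroboration with enol-ether hydrolysis (trans OH/OMe), lipase resolution.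
5. Ring order: furan ring built aromatic (step 1); cyclohexane ring from arene reduction (step 4); the dihydrofuran ring arises by dearomatisation in step 7, with no later ring closure.

Assumption: compounds 1, 2, 6 (0.5 M in THF) and 8 are bought; primed locants are the cyclohexane carbons of the target, and "C3 hydroxyl/C4 methoxy" refer to ketone numbering.

**Step 1**
Reactants: 1 5-bromo-2-hydroxy-3-methoxybenzaldehyde; 2 ethyl diazoacetate
Product: 4 ethyl 5-bromo-7-methoxy-1-benzofuran-3-carboxylate, via lactol ester 3 (not isolated)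
Conditions: HBF4·OEt2 (10 mol%), CH2Cl2, 23 °C; then conc. H2SO4, 23 °C
Reagents that add atoms: none
Why: Acid-promoted Roskamp-type addition of the diazoester with 1,2-aryl shift gives the 2-aryl-3-oxopropanoate, which closes to lactol 3 and is dehydrated to the aromatic benzofuran (benzofuran annulation of salicylaldehydes); no stereocentre.

**Step 2**
Reactants: 4 ethyl 5-bromo-7-methoxy-1-benzofuran-3-carboxylate
Product: 5 5-bromo-7-methoxy-N,N-dimethyl-1-benzofuran-3-carboxamide
Conditions: Me2NH (2 M in THF), AlMe3, toluene, 0 → 80 °C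
Reagents that add atoms: dimethylamine CNC
Why: Weinreb aminolysis with Me2AlNMe2 gives a tertiary amide that still activates C2 but, unlike an ester, cannot be trapped as a cis-fused lactone by the neighbouring tertiary alkoxide formed in step 7.

**Step 3**
Reactants: 5 5-bromo-7-methoxy-N,N-dimethyl-1-benzofuran-3-carboxamide; 6 (3-ethoxy-3-oxopropyl)zinc bromide
Product: 7 ethyl 3-[3-(dimethylcarbamoyl)-7-methoxy-1-benzofuran-5-yl]propanoate
Conditions: Pd(OAc)2 (2 mol%), SPhos (4 mol%), THF, 50 °C
Reagents that add atoms: none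
Why: Negishi cross-coupling of the ester-stabilised zinc homoenolate with the aryl bromide installs the three-carbon chain at the final carbon count; amide and ester are inert to the organozinc.

**Step 4**
Reactants: 8 1,4-dimethoxybenzene
Product: 9 1,4-dimethoxycyclohexa-1,4-diene
Conditions: Li, NH3 (l), THF, t-BuOH, −78 → −33 °C; then H2O
Reagents that add atoms: none
Why: Birch reduction leaves both donor-substituted carbons sp2, giving the symmetrical bis(enol ether).

**Step 5**
Reactants: 9 1,4-dimethoxycyclohexa-1,4-diene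
Product: 12 rac-trans-3-hydroxy-4-methoxycyclohexan-1-one, via B-alkyl-9-BBN adduct 10 (not isolated), via hydroxy enol ether 11 (not isolated)
Conditions: 9-BBN (0.8 equiv), THF, 0 → 25 °C; NaOH, H2O2, 0 °C; then 0.5 M HCl, THF–H2O, 0 °C
Reagents that add atoms: hydrogen peroxide OO; water O
Why: Enol-ether hydroboration–oxidation puts boron β to OMe and adds H and B syn, so OH and OMe end up trans; mild acid then hydrolyses the untouched second enol ether to the ketone at the correct carbon.

**Step 6**
Reactants: 12 rac-trans-3-hydroxy-4-methoxycyclohexan-1-one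
Product: 13 (3S,4S)-3-hydroxy-4-methoxycyclohexan-1-one
Conditions: Candida antarctica lipase B (Novozym 435), vinyl acetate, MTBE, 30 °C, stopped at about 52% conversion
Reagents that add atoms: none
Why: Lipase kinetic resolution by transesterification acylates the (3R)-carbinol (Kazlauskas rule, as for trans-2-methoxycyclohexanol) and leaves the (3S,4S)-alcohol, which carries both ring stereocentres of the target.

**Step 7**
Reactants: 7 ethyl 3-[3-(dimethylcarbamoyl)-7-methoxy-1-benzofuran-5-yl]propanoate; 13 (3S,4S)-3-hydroxy-4-methoxycyclohexan-1-one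
Product: 15 ethyl 3-[(2S,3S)-3-(dimethylcarbamoyl)-2-[(1S,3S,4S)-1,3-dihydroxy-4-methoxycyclohexyl]-7-methoxy-2,3-dihydro-1-benzofuran-5-yl]propanoate, via cis amide 14 (not isolated)
Conditions: SmI2 (3 equiv), t-BuOH (2 equiv), THF, −20 → 0 °C, no HMPA; then NaOEt (excess over samarium), EtOH, 50 °C
Reagents that add atoms: none
Why: Proposed new method: SmI2 turns the ketone into a ketyl radical anion whose carbonyl carbon, normally an electrophile, adds as a nucleophilic radical to C2 of 7 (the β-carbon of the unsaturated amide, also an electrophilic site); the benzylic α-amido radical is reduced to the samarium enolate and protonated, and ethoxide then equilibrates C3 to the trans amide; trivalent samarium bridging the ketyl oxygen and the axial C3 hydroxyl forces equatorial C–C bond formation (tertiary OH cis to secondary OH), and the amide carbonyl binding the same metal with the benzo ring turned away is expected to expose the C2 face that gives 2S; the closest known chemistry is the hydroxyl-directed SmI2 ketyl–olefin coupling of β-hydroxy ketones with acrylates and acrylamides and the dearomatising ketyl addition to 3-acyl indoles and benzofurans.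

**Step 8**
Reactants: 15 ethyl 3-[(2S,3S)-3-(dimethylcarbamoyl)-2-[(1S,3S,4S)-1,3-dihydroxy-4-methoxycyclohexyl]-7-methoxy-2,3-dihydro-1-benzofuran-5-yl]propanoate
Product: 16 (1S,3S,4S)-1-[(2S,3R)-3-(hydroxymethyl)-5-(3-hydroxypropyl)-7-methoxy-2,3-dihydro-1-benzofuran-2-yl]-4-methoxycyclohexane-1,3-diol
Conditions: LiH2N·BH3 (8 equiv, from BH3·NH3 and n-BuLi, THF, 0 °C), THF, 0 → 23 °C; then H2O, aq. NaOH
Reagents that add atoms: none
Why: Lithium amidotrihydroborate reduces hindered tertiary amides to primary alcohols by C–N cleavage and esters to alcohols, so both carbonyls reach the CH2OH level in one operation without touching a stereocentre (the C3 descriptor changes from S to R only through CIP priorities).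

**Compound list**
1 | 5-bromo-2-hydroxy-3-methoxybenzaldehyde | O=Cc1cc(Br)cc(OC)c1O | starting material
2 | ethyl diazoacetate | CCOC(=O)C=[N+]=[N-] | starting material
3 | ethyl 5-bromo-2-hydroxy-7-methoxy-2,3-dihydro-1-benzofuran-3-carboxylate (lactol, stereoisomer mixture) | CCOC(=O)C1C(O)Oc2c(OC)cc(Br)cc12 | intermediate
4 | ethyl 5-bromo-7-methoxy-1-benzofuran-3-carboxylate | CCOC(=O)c1coc2c(OC)cc(Br)cc12 | intermediate
5 | 5-bromo-7-methoxy-N,N-dimethyl-1-benzofuran-3-carboxamide | CN(C)C(=O)c1coc2c(OC)cc(Br)cc12 | intermediate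
6 | (3-ethoxy-3-oxopropyl)zinc bromide | CCOC(=O)CC[Zn]Br | starting material
7 | ethyl 3-[3-(dimethylcarbamoyl)-7-methoxy-1-benzofuran-5-yl]propanoate | CCOC(=O)CCc1cc(OC)c2occ(C(=O)N(C)C)c2c1 | intermediate
8 | 1,4-dimethoxybenzene | COc1ccc(OC)cc1 | starting material
9 | 1,4-dimethoxycyclohexa-1,4-diene | COC1=CCC(OC)=CC1 | intermediate
10 | rac-9-(trans-3,6-dimethoxycyclohex-3-en-1-yl)-9-borabicyclo[3.3.1]nonane (boron trans to the C6 methoxy; one enantiomer drawn) | COC1=CC[C@H](OC)[C@@H](B2C3CCCC2CCC3)C1 | intermediate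
11 | (1RS,6RS)-3,6-dimethoxycyclohex-3-en-1-ol (racemic trans; one enantiomer drawn) | COC1=CC[C@H](OC)[C@@H](O)C1 | intermediate
12 | (3RS,4RS)-3-hydroxy-4-methoxycyclohexan-1-one (racemic trans; one enantiomer drawn) | O=C1CC[C@H](OC)[C@@H](O)C1 | intermediate
13 | (3S,4S)-3-hydroxy-4-methoxycyclohexan-1-one | O=C1CC[C@H](OC)[C@@H](O)C1 | intermediate
14 | ethyl 3-[(2S,3R)-3-(dimethylcarbamoyl)-2-[(1S,3S,4S)-1,3-dihydroxy-4-methoxycyclohexyl]-7-methoxy-2,3-dihydro-1-benzofuran-5-yl]propanoate (2,3-cis) | COc1cc(CCC(=O)OCC)cc2c1O[C@H]([C@]1(O)CC[C@H](OC)[C@@H](O)C1)[C@@H]2C(=O)N(C)C | intermediate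
15 | ethyl 3-[(2S,3S)-3-(dimethylcarbamoyl)-2-[(1S,3S,4S)-1,3-dihydroxy-4-methoxycyclohexyl]-7-methoxy-2,3-dihydro-1-benzofuran-5-yl]propanoate (2,3-trans) | COc1cc(CCC(=O)OCC)cc2c1O[C@H]([C@]1(O)CC[C@H](OC)[C@@H](O)C1)[C@H]2C(=O)N(C)C | intermediate
16 | (1S,3S,4S)-1-[(2S,3R)-3-(hydroxymethyl)-5-(3-hydroxypropyl)-7-methoxy-2,3-dihydro-1-benzofuran-2-yl]-4-methoxycyclohexane-1,3-diol | COc1cc(CCCO)cc2c1O[C@H]([C@]1(O)CC[C@H](OC)[C@@H](O)C1)[C@H]2CO | target

**Step count**
Total: 8 steps. Longest linear sequence: 5 steps (1 → 2 → 3 → 7 → 8, or 4 → 5 → 6 → 7 → 8).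

**Steps most likely to fail, with fallbacks**

Step 7 is the main risk, for three reasons:
- The twisted tertiary amide may be too weak a radical acceptor, so that 13 is simply reduced.
- The facial selectivity at C2 rests on an untested three-point samarium chelate.
- The samarium enolate or the ethoxide stage could open the dihydrofuran by loss of phenoxide.

The fallback sets out from 4 and 13 and comes back at 16. Negishi coupling of 4 with 6 gives the diester ethyl 5-(3-ethoxy-3-oxopropyl)-7-methoxy-1-benzofuran-3-carboxylate F1, which carries the planar ester acceptor of the classical chelation-controlled ketyl–olefin lactonisation. SmI2/t-BuOH/THF coupling of F1 with 13 is allowed to run on to the cis-fused spirolactone (2S,3R)-5-(3-ethoxy-3-oxopropyl)-2-[(1S,3S,4S)-1,3-dihydroxy-4-methoxycyclohexyl]-7-methoxy-2,3-dihydro-1-benzofuran-3-carboxylic acid γ-lactone (closed onto the cyclohexane C1 oxygen) F2. Ring-opening aminolysis with Me2AlNMe2, which also converts the side-chain ester, gives the cis bis-amide 3-[(2S,3R)-3-(dimethylcarbamoyl)-2-[(1S,3S,4S)-1,3-dihydroxy-4-methoxycyclohexyl]-7-methoxy-2,3-dihydro-1-benzofuran-5-yl]-N,N-dimethylpropanamide F3. NaOMe in MeOH epimerises C3 to the trans bis-amide 3-[(2S,3S)-3-(dimethylcarbamoyl)-2-[(1S,3S,4S)-1,3-dihydroxy-4-methoxycyclohexyl]-7-methoxy-2,3-dihydro-1-benzofuran-5-yl]-N,N-dimethylpropanamide F4, and LiH2N·BH3 reduces both amides to 16. This fallback addresses acceptor reactivity only; if C2 selectivity is poor, the C2 epimers would have to be separated.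

Step 5 can over-run to double hydroboration of the bis(enol ether), and the free β-hydroxy ketone can dehydrate during hydrolysis. The fallback sets out from 9 and comes back at 12, desymmetrising the diene before the borane is used. Ethylene glycol (1 equiv) with pyridinium p-toluenesulfonate converts one enol ether into the ketal 8-methoxy-1,4-dioxaspiro[4.5]dec-7-ene F5. BH3·THF followed by NaOH/H2O2 gives (7RS,8RS)-8-methoxy-1,4-dioxaspiro[4.5]decan-7-ol F6. Pyridinium p-toluenesulfonate in wet acetone then releases 12.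

Step 8 may stall at the hindered C3 amide or give some amine by C–O cleavage. The fallback sets out from 15 and comes back at 16 in two stages through the aldehyde. Cp2Zr(H)Cl in THF reduces the tertiary amide selectively to ethyl 3-[(2S,3S)-2-[(1S,3S,4S)-1,3-dihydroxy-4-methoxycyclohexyl]-3-formyl-7-methoxy-2,3-dihydro-1-benzofuran-5-yl]propanoate F7; its trans geometry prevents lactol formation. LiBH4 in THF–MeOH then reduces aldehyde and ester together to 16.

**Further compounds**
F1 | step 7 | ethyl 5-(3-ethoxy-3-oxopropyl)-7-methoxy-1-benzofuran-3-carboxylate | CCOC(=O)CCc1cc(OC)c2occ(C(=O)OCC)c2c1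
F2 | step 7 | (2S,3R)-5-(3-ethoxy-3-oxopropyl)-2-[(1S,3S,4S)-1,3-dihydroxy-4-methoxycyclohexyl]-7-methoxy-2,3-dihydro-1-benzofuran-3-carboxylic acid γ-lactone (cis-fused spirolactone) | COc1cc(CCC(=O)OCC)cc2c1O[C@H]3[C@@H]2C(=O)O[C@]34CC[C@H](OC)[C@@H](O)C4
F3 | step 7 | 3-[(2S,3R)-3-(dimethylcarbamoyl)-2-[(1S,3S,4S)-1,3-dihydroxy-4-methoxycyclohexyl]-7-methoxy-2,3-dihydro-1-benzofuran-5-yl]-N,N-dimethylpropanamide | COc1cc(CCC(=O)N(C)C)cc2c1O[C@H]([C@]1(O)CC[C@H](OC)[C@@H](O)C1)[C@@H]2C(=O)N(C)C
F4 | step 7 | 3-[(2S,3S)-3-(dimethylcarbamoyl)-2-[(1S,3S,4S)-1,3-dihydroxy-4-methoxycyclohexyl]-7-methoxy-2,3-dihydro-1-benzofuran-5-yl]-N,N-dimethylpropanamide | COc1cc(CCC(=O)N(C)C)cc2c1O[C@H]([C@]1(O)CC[C@H](OC)[C@@H](O)C1)[C@H]2C(=O)N(C)C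
F5 | step 5 | 8-methoxy-1,4-dioxaspiro[4.5]dec-7-ene | COC1=CCC2(CC1)OCCO2
F6 | step 5 | (7RS,8RS)-8-methoxy-1,4-dioxaspiro[4.5]decan-7-ol (racemic trans; one enantiomer drawn) | C12(OCCO1)CC[C@H](OC)[C@@H](O)C2
F7 | step 8 | ethyl 3-[(2S,3S)-2-[(1S,3S,4S)-1,3-dihydroxy-4-methoxycyclohexyl]-3-formyl-7-methoxy-2,3-dihydro-1-benzofuran-5-yl]propanoate | COc1cc(CCC(=O)OCC)cc2c1O[C@H]([C@]1(O)CC[C@H](OC)[C@@H](O)C1)[C@H]2C=O
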